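The pyranone ring C of the flavanone half is disconnected at C2–C3 and C4–C4a. A racemic O-aryl acylal, made from 3,5-dimethoxyphenol and an aldehyde that already carries the protected luteolin half, is ionized by a chiral acid to an O-aryl oxocarbenium ion. Ethoxyacetylene, a ketene equivalent, adds to C2 and its ketenium carbon C4 is captured by C4a of ring A, a formal (4+2) annulation that also sets C2. It exploits the benzylic, O1-bearing C2 as a latent cation and the phloroglucinol-type ring A, whose C4a lies between O1 and O5 and whose symmetry removes any regiochemical question. Chelation-controlled 5-O-demethylation ends the route.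

Key step: step 4

Remark: flavonoid numbering is used (O1, C2, C3, C4, C4a, C5 to C8, C8a; primes for the 2-aryl ring); the sense of induction of the chiral acid in step 4 cannot be derived from precedent, so it is to be established on the first run.

Step 1
Reactants: 1 luteolin
Product: 2 7,4'-di-O-benzylluteolin
Conditions: BnBr (2.1 equiv), K2CO3 (2.2 equiv), DMF, 0 °C to rt
Reagents that add atoms: benzyl bromide, BrCc1ccccc1
Why: Williamson etherification under acidity control: the 7-OH and 4'-OH are the two most acidic hydroxyls (each conjugated to the C4 carbonyl), the 5-OH is locked in a hydrogen bond to that carbonyl and the 3'-OH is the least acidic free phenol, so about two equivalents of base and halide should give mainly the 7,4'-diether, which is separated from under- and over-alkylated material.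

Step 2
Reactants: 2 7,4'-di-O-benzylluteolin; 3 4-fluorobenzaldehyde
Product: 4 4-{2-(benzyloxy)-5-[7-(benzyloxy)-5-hydroxy-4-oxo-4H-chromen-2-yl]phenoxy}benzaldehyde
Conditions: 3 (1.1 equiv), K2CO3 (1.5 equiv), DMF, 90 °C
Reagents that add atoms: none
Why: Nucleophilic aromatic substitution (SNAr) of the formyl-activated fluoride by the 3'-phenoxide through a Meisenheimer adduct should form the diaryl ether of the target, the chelated 5-OH being too weakly nucleophilic to compete.

Step 3
Reactants: 4 the aldehyde of step 2; 5 3,5-dimethoxyphenol
Product: 7 racemic O-aryl acylal (3,5-dimethoxyphenoxy)(aryl)methyl pivalate, via alpha-chlorobenzyl pivalate 6 (not isolated)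
Conditions: PivCl (1.1 equiv), ZnCl2 (10 mol%), CH2Cl2, 0 °C to rt; then added to 5/NaH (1.6 equiv), THF–DMF, −40 to 0 °C; NaHCO3 work-up, Et3N-buffered silica
Reagents that add atoms: pivaloyl chloride, CC(C)(C)C(Cl)=O
Why: Zinc chloride-catalysed addition of the acyl chloride across the aldehyde C=O should give the alpha-chloroalkyl ester, whose benzylic chloride is displaced at oxygen by the hard sodium phenoxide in a dipolar aprotic medium (Williamson-type synthesis of acyloxyalkyl aryl ethers), the hindered pivaloyl group suppressing acyl transfer; the acetal carbon forms racemic, which is of no consequence.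

Step 4
Reactants: 7 the racemic O-aryl acylal; 8 ethoxyacetylene
Product: 10 (2S)-5,7-dimethoxyflavanone carrying the 7,4'-di-O-benzylluteolin-3'-yl ether at C4', via 4-ethoxy-2H-chromene enol ether 9 (not isolated)
Conditions: 8 (3 equiv, solution in hexanes), chiral IDPi acid HN[P(=NSO2CF3)(O2-binaphthyl)]2 from 3,3'-Ar2-BINOL, Ar = 3,5-(CF3)2C6H3 (5 mol%, enantiomer chosen for the 2S configuration of 9), CH2Cl2, −78 °C; then 0.5 M aq HCl, THF, 0 °C
Reagents that add atoms: water, O
Why: Proposed new method: the chiral acid protonates the pivalate carbonyl of 7 and the carboxylate, by far the better leaving group of the two acetal oxygens, departs to leave the O-aryl oxocarbenium ion (O1=C2) paired with the confined imidodiphosphorimidate anion; the CH terminus of 8 adds to C2 (C2–C3 bond), the ethoxyketenium carbon so formed is acylated at once by the ortho carbon of the 3,5-dimethoxyphenoxy ring (C4–C4a bond), and loss of the ring proton returns the acid and gives enol ether 9, which aqueous acid hydrolyses through C3 protonation to ketone 10. The closest known reaction types are the oxa-Povarov reaction of aryl oxocarbenium ions with alkenes (Prins-type addition, then Friedel–Crafts closure), the Friedel–Crafts capture of ketenium ions generated from ynol ethers and siloxyalkynes, and asymmetric counteranion-directed reactions of oxocarbenium ion pairs such as the catalytic oxa-Pictet–Spengler reaction. Ring C closes in a formal (4+2) manner by a six-membered Friedel–Crafts closure that is 6-endo-dig with respect to the former alkyne. C2 is the only new stereocenter and is set in the first C–C bond formation by the chiral anion, which should shield one face of the planar E-configured cation, while the racemic acetal center of 7 is erased on ionization so that both enantiomers converge. The step needs ionization toward the O-aryl cation, which the carboxylate leaving group secures, C-attack of 8 ahead of intermolecular arylation or alkyne protonation, which the low temperature, the excess of 8 and the fast O-protonation of the ester should secure, and ring closure ahead of loss of the aryloxy group, which the phloroglucinol-type nucleophilicity of C4a (between O1 and O5) should secure; both ortho positions of ring A are equivalent, so no regiochemical question arises. The flavone carbonyl, held in a hydrogen bond by its 5-OH, and the benzyl ethers should be spectators, and the cold quench keeps the acid-labile C2–O1 bond of 9 intact.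

Step 5
Reactants: 10 the (2S)-5,7-dimethoxyflavanone of step 4
Product: 11 the target
Conditions: BCl3 (1 M in CH2Cl2, 8 equiv), C6HMe5 (6 equiv), CH2Cl2, −78 °C to rt; then MeOH, H2O
Reagents that add atoms: none
Why: Boron trichloride should cleave the two aryl benzyl ethers at low temperature, with pentamethylbenzene as a non-basic trap for the benzyl cations, and on warming remove only the 5-O-methyl group of the flavanone through the six-membered boron chelate with the C4 carbonyl, while the unchelated 7-methoxy group and the diaryl ether stay; no base is present, so C2 should keep its configuration.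

Compound list
1 | luteolin, 2-(3,4-dihydroxyphenyl)-5,7-dihydroxy-4H-chromen-4-one | Oc1cc(-c2cc(=O)c3c(O)cc(O)cc3o2)ccc1O | starting material
2 | 7,4'-di-O-benzylluteolin, 7-(benzyloxy)-2-[4-(benzyloxy)-3-hydroxyphenyl]-5-hydroxy-4H-chromen-4-one | Oc1cc(-c2cc(=O)c3c(O)cc(OCc4ccccc4)cc3o2)ccc1OCc1ccccc1 | intermediate
3 | 4-fluorobenzaldehyde | O=Cc1ccc(F)cc1 | starting material
4 | 4-{2-(benzyloxy)-5-[7-(benzyloxy)-5-hydroxy-4-oxo-4H-chromen-2-yl]phenoxy}benzaldehyde | O=Cc1ccc(Oc2cc(-c3cc(=O)c4c(O)cc(OCc5ccccc5)cc4o3)ccc2OCc2ccccc2)cc1 | intermediate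
5 | 3,5-dimethoxyphenol | COc1cc(O)cc(OC)c1 | starting material
6 | racemic chloro(aryl)methyl pivalate, aryl being the 4-(aryloxy)phenyl group of 4 | CC(C)(C)C(=O)OC(Cl)c1ccc(Oc2cc(-c3cc(=O)c4c(O)cc(OCc5ccccc5)cc4o3)ccc2OCc2ccccc2)cc1 | intermediate
7 | racemic (3,5-dimethoxyphenoxy)(aryl)methyl pivalate, aryl as in 6 | COc1cc(OC)cc(OC(OC(=O)C(C)(C)C)c2ccc(Oc3cc(-c4cc(=O)c5c(O)cc(OCc6ccccc6)cc5o4)ccc3OCc3ccccc3)cc2)c1 | intermediate
8 | ethoxyacetylene (ethoxyethyne) | C#COCC | starting material
9 | (2S)-4-ethoxy-5,7-dimethoxy-2-aryl-2H-chromene, aryl as in 6 | COc1cc(OC)c2c(c1)O[C@H](c1ccc(Oc3cc(-c4cc(=O)c5c(O)cc(OCc6ccccc6)cc5o4)ccc3OCc3ccccc3)cc1)C=C2OCC | intermediate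
10 | (2S)-2-aryl-5,7-dimethoxychroman-4-one, aryl as in 6 | COc1cc(OC)c2c(c1)O[C@H](c1ccc(Oc3cc(-c4cc(=O)c5c(O)cc(OCc6ccccc6)cc5o4)ccc3OCc3ccccc3)cc1)CC2=O | intermediate
11 | (2S)-2-{4-[5-(5,7-dihydroxy-4-oxo-4H-chromen-2-yl)-2-hydroxyphenoxy]phenyl}-5-hydroxy-7-methoxychroman-4-one | COc1cc(O)c2c(c1)O[C@H](c1ccc(Oc3cc(-c4cc(=O)c5c(O)cc(O)cc5o4)ccc3O)cc1)CC2=O | target

Total step count: 5. Longest linear sequence: 5 steps (1 to 11 through 2, 4, 7 and 10).

Steps most likely to fail

Step 4 (proposed new method). The ion pair may discriminate the two faces of the cation poorly. The acid may protonate and oligomerize the ynol ether, or be held back by the basic flavone. The cation may arylate a second molecule, or the ketenium stage may collapse with loss of the aryloxy group before ring closure. The fallback uses known chemistry, sets out from 4 and comes back at 10. Claisen–Schmidt condensation of 4 with commercial 1-(2-hydroxy-4,6-dimethoxyphenyl)ethanone (KOH, EtOH–THF, rt) should give the (E)-2'-hydroxychalcone F1. Oxa-Michael ring closure (NaOAc, EtOH, reflux) should give the racemic flavanone F2. Asymmetric transfer hydrogenation run as a kinetic resolution (Cp*RhCl[(R,R)-TsDPEN], HCO2H/Et3N, EtOAc, rt, stopped near half conversion) should reduce the (2R) ketone to the cis-(2R,4R)-flavan-4-ol F3 and leave the (2S) ketone 10, which is separated and taken into step 5.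

Step 3. The addition of the acyl chloride to the electron-rich aldehyde may lie on the wrong side of its equilibrium. The phenoxide may be acylated or C-alkylated instead of O-alkylated, and the acylal may ionize and hydrolyse during purification. The fallback sets out from 4 and comes back at 10. Benzotriazole and SOCl2 (CH2Cl2, rt) should give the 1-(alpha-chlorobenzyl)benzotriazole F4, and sodium 3,5-dimethoxyphenoxide (THF, 0 °C) the bench-stable benzotriazole N,O-acetal F5, a precursor of the same O-aryl oxocarbenium ion. Its basic leaving group calls for a stoichiometric Lewis acid (ZnBr2 or SnCl4, CH2Cl2, −78 °C, with 8, then aqueous acid). The annulation would then give the racemic flavanone F2, which the kinetic resolution described above turns into 10.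

Step 5. Ether cleavage may be incomplete or go too far (loss of the 7-O-methyl group). Benzyl cations may re-alkylate the electron-rich rings, and the Lewis acid may open ring C reversibly with erosion of configuration at C2. The fallback sets out from 10 and comes back at 11. Hydrogenolysis (H2, 10% Pd on carbon, THF–EtOAc, rt) should give the triphenol F6, and AlCl3 in MeCN (rt) should then remove only the chelated 5-O-methyl group to give 11.

Further compounds
F1 | step 4 | (E)-1-(2-hydroxy-4,6-dimethoxyphenyl)-3-aryl-prop-2-en-1-one, aryl as in 6 | COc1cc(O)c(C(=O)/C=C/c2ccc(Oc3cc(-c4cc(=O)c5c(O)cc(OCc6ccccc6)cc5o4)ccc3OCc3ccccc3)cc2)c(OC)c1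
F2 | step 4 | racemic 2-aryl-5,7-dimethoxychroman-4-one, aryl as in 6 | COc1cc(OC)c2c(c1)OC(c1ccc(Oc3cc(-c4cc(=O)c5c(O)cc(OCc6ccccc6)cc5o4)ccc3OCc3ccccc3)cc1)CC2=O
F3 | step 4 | (2R,4R)-2-aryl-5,7-dimethoxychroman-4-ol, aryl as in 6 | COc1cc(OC)c2c(c1)O[C@@H](c1ccc(Oc3cc(-c4cc(=O)c5c(O)cc(OCc6ccccc6)cc5o4)ccc3OCc3ccccc3)cc1)C[C@H]2O
F4 | step 3 | racemic 1-[chloro(aryl)methyl]-1H-benzotriazole, aryl as in 6 | ClC(n1nnc2ccccc21)c1ccc(Oc2cc(-c3cc(=O)c4c(O)cc(OCc5ccccc5)cc4o3)ccc2OCc2ccccc2)cc1
F5 | step 3 | racemic 1-[(3,5-dimethoxyphenoxy)(aryl)methyl]-1H-benzotriazole, aryl as in 6 | COc1cc(OC)cc(OC(n2nnc3ccccc32)c2ccc(Oc3cc(-c4cc(=O)c5c(O)cc(OCc6ccccc6)cc5o4)ccc3OCc3ccccc3)cc2)c1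
F6 | step 5 | (2S)-2-{4-[5-(5,7-dihydroxy-4-oxo-4H-chromen-2-yl)-2-hydroxyphenoxy]phenyl}-5,7-dimethoxychroman-4-one | COc1cc(OC)c2c(c1)O[C@H](c1ccc(Oc3cc(-c4cc(=O)c5c(O)cc(O)cc5o4)ccc3O)cc1)CC2=O
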